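The green flask cannot end with more mono adduct than 50.0% of the starting material charged, because each mono adduct takes one partner and the partner charged is half the starting material; partner is the limiting reagent there.

| flask | starting material | partner | remark | time |
|---|---|---|---|---|
| winter | 0.20 M | 0.065 M | run made earlier |  |
| midnight | 0.26 M | 0.065 M | run made earlier |  |
| green | 0.13 M | 0.0650 M |  | 4.0 min |
| violet | 0.13 M | 0.130 M |  | 4.0 min |
| red | 0.13 M | 0.156 M |  | 4.0 min |

| run | time / s | mono adduct / % | tris adduct / % |
|---|---|---|---|
| winter | 10.0 | 20.3 | 0 |
| winter | 15.0 | 23.9 | 0.5 |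
| winter | 30.0 | 30.2 | 0.3 |
| winter | 50.0 | 32.6 | 1.1 |
| midnight | 12.0 | 19.7 | 0 |
| midnight | 25.0 | 23.7 | 0 |
| midnight | 40.0 | 25.0 | 0 |
| midnight | 50.0 | 24.4 | 0.2 |

(standard deviation of a reading: 0.5 percentage points)

* amount of mono adduct at the end, in percent of the starting material charged, for each flask in turn (green, violet, red)

I read the first addition as a bimolecular step. The first reading of each earlier run, put into the integrated second-order law, gives 0.558 L mol⁻¹ s⁻¹ in winter and 0.569 L mol⁻¹ s⁻¹ in midnight, so I carry the mean k, 0.563 L mol⁻¹ s⁻¹.

My bound from above, as good as a k read from scattered readings allows, is Y, the mono adduct reckoned from this first addition at 4.0 min with nothing further happening to it. In violet, with equal charges and [starting material] taken as charged, Y is k[starting material]t/(1+k[starting material]t), which is 94.6%.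

| Flask | Ceiling from the charges | Y |
|---|---|---|
| green | 50.0% | 50.0% |
| violet | 100% | 94.6% |
| red | 100% | 99.5% |

For a floor I compute the correction to Y. I take tris adduct as costing one mono adduct and two further partners, and I let it grow as s[mono adduct]/[starting material] per starting material consumed. The last readings of both runs give the selectivity factor s as 0.125, and the partner balance then puts violet at 56.1%. Winter's last tris reading stands 2.20 scatter widths above zero, so s is a rough reading, and I expect violet in the upper part of this bracket.

The forecast gives 45.7%, 75% and 80%, reasoning that “Each tris costs two extra partners.”, and its violet value lies inside my bracket.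

The flasks end at 49.3%, 90.3% and 93.3%.

    partner + double product → tris adduct (k = 1.60 L mol⁻¹ s⁻¹)
    partner + tris adduct ⇌ tetra adduct (K = 110 L mol⁻¹, k = 1.70 L mol⁻¹ s⁻¹)
    starting material + partner → mono adduct (k = 0.580 L mol⁻¹ s⁻¹)
    double product → decomposed reagent (k = 0.120 s⁻¹)
    partner + mono adduct → double product (k = 0.00940 L mol⁻¹ s⁻¹)

In violet, Y less the result is 4.3 percentage points, and at 4.00 min that flask holds 2.09% decomposed reagent beside 0.403% tris adduct. In red, Y less the result is 6.2 points, and decomposed reagent stands at 3.85% at 4.00 min.

The earlier runs and the new flask come from a simulation with made-up constants, noise included.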